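## Retrosynthetic overview
1. Only the lactone ring has to be made, because all three benzene rings are bought. It is closed last, from the hydroxy acid released by one global ether and ester cleavage.
2. C8–C(=O) bond: Friedel–Crafts cinnamoylation of the trimethoxyaryl ring, which has two equivalent C–H sites. 3,4-Dimethoxycinnamic acid brings in the whole caffeoyl unit at once.
3. Key disconnection C4–C4a: a chiral copper ester homoenolate, made by reversed hydrocupration of tert-butyl cinnamate, is coupled with 2-bromo-1,3,5-trimethoxybenzene under palladium co-catalysis. This one step builds the diarylmethine and sets (R)-C4.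
4. Forward order: C4–C4a bond with the stereocentre, then the C8 acyl group, then deprotection with lactone closure.

Assumption: the alkyl transfer from copper to palladium in step 1 is taken as stereoretentive, and (R,R)-Ph-BPE as the ligand antipode that gives (R)-3. If the first run gives the (S)-ester, the equally available (S,S)-Ph-BPE is used and nothing else changes.

## Route

Step 1
Reactants: 1 tert-butyl (E)-cinnamate; 2 2-bromo-1,3,5-trimethoxybenzene
Product: 4 tert-butyl (R)-3-phenyl-3-(2,4,6-trimethoxyphenyl)propanoate, via copper homoenolate 3 (not isolated)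
Conditions: 1 (1.5 equiv), Cu(OAc)2 (5 mol %), (R,R)-Ph-BPE (5.5 mol %), [Pd(cinnamyl)Cl]2 (2.5 mol %), BrettPhos (5.5 mol %), MePh2SiH (2 equiv), NaOSiMe3 (2 equiv), THF, 40 °C, 24 h, argon
Reagents that add atoms: none
Why: Proposed new method: a Ph-BPE-ligated monovalent copper hydride is known to add to cinnamic esters with reversed regiochemistry (hydride to the alpha carbon, copper to the benzylic beta carbon) and with ligand-controlled facial selectivity, which gives the configurationally defined ester homoenolate 3 and so sets C4; 3 is intercepted by the divalent arylpalladium bromide formed from 2 and BrettPhos-ligated zerovalent palladium (stereospecific alkyl transfer from copper to palladium, then reductive elimination), so the beta carbon of an enoate and the C–Br carbon of an aryl bromide, both electrophilic by nature, are joined; the closest known reaction types are the copper hydride catalysed beta-amination of cinnamates and the dual copper hydride/palladium asymmetric hydroarylation of vinylarenes with aryl bromides.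

Step 2
Reactants: 4 tert-butyl (R)-3-phenyl-3-(2,4,6-trimethoxyphenyl)propanoate; 5 (E)-3,4-dimethoxycinnamic acid
Product: 7 tert-butyl (R)-3-{3-[(E)-3-(3,4-dimethoxyphenyl)prop-2-enoyl]-2,4,6-trimethoxyphenyl}-3-phenylpropanoate, via mixed anhydride 6 (not isolated)
Conditions: 5 (1.2 equiv), (CF3CO)2O (1.2 equiv), CH2Cl2, 0 °C, 30 min; then 4, 0 °C to rt, 2 h
Reagents that add atoms: none
Why: Friedel–Crafts acylation: the acyl trifluoroacetate 6 ionises to a well-stabilised cinnamoyl cation that the very electron-rich ring of 4 takes up at either of its two equivalent C–H positions (one product, with the E-alkene and C4 untouched), while the CF3CO2H formed is too dilute to cleave the tert-butyl ester within the reaction time.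

Step 3
Reactants: 7 tert-butyl (R)-3-{3-[(E)-3-(3,4-dimethoxyphenyl)prop-2-enoyl]-2,4,6-trimethoxyphenyl}-3-phenylpropanoate
Product: 9 (4R)-8-[(E)-3-(3,4-dihydroxyphenyl)prop-2-enoyl]-5,7-dihydroxy-4-phenylchroman-2-one, via hydroxy acid 8 (not isolated)
Conditions: BBr3 (12 equiv), CH2Cl2, −78 °C to rt, 14 h, argon; ice/1 M HCl (pH below 2), EtOAc; then TsOH·H2O (10 mol %), MeCN, rt, 2 h
Reagents that add atoms: none
Why: Lewis-acid aryl methyl ether cleavage followed by acid-catalysed lactonisation: BBr3 removes all five O-methyl groups and the tert-butyl group, hydroxy acid 8 closes spontaneously because the crowded 3,3-diarylpropanoic acid is held next to the phenols, the two possible lactones equilibrate through 8 under acid toward the one on the oxygen ortho to the ketone (the para-hydroxyl and the chelated ortho-hydroxyl stay free, as in the known drift of 6-acyl- to 8-acyl-5,7-dihydroxy-4-phenylcoumarins), the strongly acidic work-up keeps the chalcone from closing to a flavanone (which needs the phenoxide), and C4 carries no ionisable bond, so its (R)-configuration is kept.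

## Compound list
1 | tert-butyl (E)-cinnamate | CC(C)(C)OC(=O)/C=C/c1ccccc1 | starting material
2 | 2-bromo-1,3,5-trimethoxybenzene | COc1cc(OC)c(Br)c(OC)c1 | starting material
3 | tert-butyl (R)-3-cuprio-3-phenylpropanoate, copper ester homoenolate (Ph-BPE on copper omitted, not isolated) | CC(C)(C)OC(=O)C[C@H](c1ccccc1)[Cu] | intermediate
4 | tert-butyl (R)-3-phenyl-3-(2,4,6-trimethoxyphenyl)propanoate | CC(C)(C)OC(=O)C[C@H](c1ccccc1)c1c(OC)cc(OC)cc1OC | intermediate
5 | (E)-3,4-dimethoxycinnamic acid | COc1ccc(/C=C/C(=O)O)cc1OC | starting material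
6 | (E)-3-(3,4-dimethoxyphenyl)acrylic trifluoroacetic anhydride (not isolated) | COc1ccc(/C=C/C(=O)OC(=O)C(F)(F)F)cc1OC | intermediate
7 | tert-butyl (R)-3-{3-[(E)-3-(3,4-dimethoxyphenyl)prop-2-enoyl]-2,4,6-trimethoxyphenyl}-3-phenylpropanoate | CC(C)(C)OC(=O)C[C@H](c1ccccc1)c1c(OC)cc(OC)c(C(=O)/C=C/c2ccc(OC)c(OC)c2)c1OC | intermediate
8 | (R)-3-{3-[(E)-3-(3,4-dihydroxyphenyl)prop-2-enoyl]-2,4,6-trihydroxyphenyl}-3-phenylpropanoic acid (not isolated) | OC(=O)C[C@H](c1ccccc1)c1c(O)cc(O)c(C(=O)/C=C/c2ccc(O)c(O)c2)c1O | intermediate
9 | (4R)-8-[(E)-3-(3,4-dihydroxyphenyl)prop-2-enoyl]-5,7-dihydroxy-4-phenylchroman-2-one (CNP0187838.1) | O=C1C[C@H](c2ccccc2)c2c(O)cc(O)c(C(=O)/C=C/c3ccc(O)c(O)c3)c2O1 | target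

## Step count and risks
Total steps: 3. Longest linear sequence: 3 (1 → 4 → 7 → 9).

**Step 1 (highest risk).**
- The aryl bromide is electron-rich and carries two ortho substituents, which slows both oxidative addition and the alkyl transfer from copper.
- Ordinary conjugate reduction of 1 and hydrodebromination of 2 compete with the coupling.
- The diphosphine may migrate from copper to palladium.

The fallback sets out from 1 and comes back at 4. It makes the homoenolate as an isolable boron compound and forms the aryl–alkyl bond without placing a metal at the crowded carbon. Copper-catalysed asymmetric conjugate borylation of 1 (B2pin2, CuCl, NaOtBu, the Josiphos antipode that gives the (R)-product, MeOH, THF, rt) gives tert-butyl (R)-3-phenyl-3-(4,4,5,5-tetramethyl-1,3,2-dioxaborolan-2-yl)propanoate F1. F1 is added at −78 °C to the dilithio species made from commercial 4-bromo-3,5-dimethoxyphenol (MeLi, then t-BuLi, THF), which gives the dilithium aryl alkyl pinacol boronate complex F2. Activation of its phenoxide oxygen with Martin sulfurane triggers a stereoretentive 1,2-shift of the benzylic carbon from boron to the ipso carbon. Loss of boron then rearomatises the ring to tert-butyl (R)-3-(4-hydroxy-2,6-dimethoxyphenyl)-3-phenylpropanoate F3. O-Methylation (MeI, K2CO3, acetone) returns to 4.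

**Step 3.**
- The acid equilibrium may leave a share of the 6-acyl lactone isomer.
- The free 2,6-dihydroxyaryl enone stage may leak to a flavanone.
- Five ether cleavages in one pot may stop short of completion.

The fallback sets out from 7 and comes back at 9. It fixes the lactone oxygen before the competing phenol is unmasked. BCl3 (3 equiv, CH2Cl2, −78 to 0 °C) removes the tert-butyl group and only the methoxy group wedged between the side chain and the ketone. That methoxy group is chelation-activated and twisted out of conjugation. The product is (R)-3-{3-[(E)-3-(3,4-dimethoxyphenyl)prop-2-enoyl]-2-hydroxy-4,6-dimethoxyphenyl}-3-phenylpropanoic acid F4. F4 has a single free phenol and can close in only one way (TsOH·H2O cat., toluene, 60 °C), giving (R)-8-[(E)-3-(3,4-dimethoxyphenyl)prop-2-enoyl]-5,7-dimethoxy-4-phenylchroman-2-one F5. BBr3 (8 equiv, CH2Cl2, −78 to 0 °C) on the closed lactone, with a cold acidic work-up, gives 9.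

**Step 2.**
- The tert-butyl ester may be partly lost in CF3CO2H.
- The ring may be trifluoroacetylated instead of cinnamoylated.
- The new enone may undergo acid-promoted hydroarylation.

The fallback sets out from 4 and comes back at 7. It builds the enone by condensation instead of transferring it whole. Friedel–Crafts acetylation (AcCl, ZnCl2, CH2Cl2, 0 °C) gives tert-butyl (R)-3-(3-acetyl-2,4,6-trimethoxyphenyl)-3-phenylpropanoate F6. Claisen–Schmidt condensation with commercial 3,4-dimethoxybenzaldehyde (KOH, EtOH, rt) gives 7. The tert-butyl ester resists the base, and C4 is not acidic enough to epimerise.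

## Further compounds
F1 | step 1 | tert-butyl (R)-3-phenyl-3-(4,4,5,5-tetramethyl-1,3,2-dioxaborolan-2-yl)propanoate | CC(C)(C)OC(=O)C[C@H](c1ccccc1)B1OC(C)(C)C(C)(C)O1
F2 | step 1 | dilithium [(1R)-3-tert-butoxy-3-oxo-1-phenylpropyl](2,6-dimethoxy-4-oxidophenyl)(pinacolato)borate | [Li+].[Li+].CC(C)(C)OC(=O)C[C@H](c1ccccc1)[B-]1(c2c(OC)cc([O-])cc2OC)OC(C)(C)C(C)(C)O1
F3 | step 1 | tert-butyl (R)-3-(4-hydroxy-2,6-dimethoxyphenyl)-3-phenylpropanoate | CC(C)(C)OC(=O)C[C@H](c1ccccc1)c1c(OC)cc(O)cc1OC
F4 | step 3 | (R)-3-{3-[(E)-3-(3,4-dimethoxyphenyl)prop-2-enoyl]-2-hydroxy-4,6-dimethoxyphenyl}-3-phenylpropanoic acid | OC(=O)C[C@H](c1ccccc1)c1c(OC)cc(OC)c(C(=O)/C=C/c2ccc(OC)c(OC)c2)c1O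
F5 | step 3 | (R)-8-[(E)-3-(3,4-dimethoxyphenyl)prop-2-enoyl]-5,7-dimethoxy-4-phenylchroman-2-one | O=C1C[C@H](c2ccccc2)c2c(OC)cc(OC)c(C(=O)/C=C/c3ccc(OC)c(OC)c3)c2O1
F6 | step 2 | tert-butyl (R)-3-(3-acetyl-2,4,6-trimethoxyphenyl)-3-phenylpropanoate | CC(C)(C)OC(=O)C[C@H](c1ccccc1)c1c(OC)cc(OC)c(C(C)=O)c1OC
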